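**Retrosynthetic overview**
- The acetate goes on last-but-one, onto the only free phenol (O-2); the final operation removes two aryl silyl ethers.
- The aryl–C(=CH2) bond comes from a Suzuki–Miyaura union of an ortho-hydroxyarylboronate with the (S)-2-bromoallylic angelate.
- Key step: the C2v-symmetric bis-silyl ether of 2-methylresorcinol is desymmetrised by one C–H hydroxylation that passes through a dearomatised cyclohexadienyl intermediate. The new OH then steers C–H borylation to its ortho carbon.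
- Side chain: Brown allylboration of 2-bromoacrolein sets the (S) centre, cross-metathesis turns allyl into prenyl, and angelic anhydride installs the Z ester.
- No ring is built; the only ring is the benzene ring of 2-methylresorcinol.

Assumption: phthaloyl peroxide (one operation from phthaloyl chloride and sodium percarbonate) and (Z)-2-methylbut-2-enoic anhydride are counted as reagents; the target is read as S at the carbinol carbon and Z in the enoate.

**Route**

Step 1
Reactants: 1 2-methylresorcinol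
Product: 2 2,6-bis(triisopropylsilyloxy)toluene
Conditions: iPr3SiCl (2.3 equiv), imidazole, DMF, 50 °C
Reagents that add atoms: triisopropylsilyl chloride, CC(C)[Si](Cl)(C(C)C)C(C)C
Why: Silyl ether formation; the bulky triisopropylsilyl groups survive aqueous base and are slow to hop to a neighbouring phenoxide, which matters from step 2 onward.

Step 2
Reactants: 2 2,6-bis(triisopropylsilyloxy)toluene
Product: 4 3-methyl-2,4-bis(triisopropylsilyloxy)phenol, via aryl hydrogen phthalate 3 (not isolated)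
Conditions: phthaloyl peroxide (1.1 equiv), (CF3)2CHOH, 23 °C; then NaHCO3, MeOH/H2O, 40 °C
Reagents that add atoms: phthaloyl peroxide, O=C1OOC(=O)c2ccccc12
Why: Arene C–H hydroxylation with phthaloyl peroxide (reverse-rebound mechanism): the peroxide adds to the ring to give a dearomatised cyclohexadienyl radical at C3 (ortho to one silyloxy group and para to the other, equivalent to C5 by symmetry), and the phthalate half ester shields the new oxygen from over-oxidation until it is cleaved by bicarbonate.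

Step 3
Reactants: 5 2-bromoprop-2-en-1-ol
Product: 7 (S)-2-bromohexa-1,5-dien-3-ol, via 2-bromoacrolein 6 (not isolated)
Conditions: MnO2, CH2Cl2, rt, filter; then (−)-Ipc2B(allyl) [from (+)-α-pinene], Et2O, −78 °C; then NaOH, H2O2, 0 °C
Reagents that add atoms: (−)-B-allyldiisopinocampheylborane, C=CCB([C@@H]1C[C@@H]2C[C@H]([C@H]1C)C2(C)C)[C@@H]1C[C@@H]2C[C@H]([C@H]1C)C2(C)C
Why: Allylic alcohol oxidation followed by Brown asymmetric allylboration through a closed chair transition state; this reagent attacks the Si face of the aldehyde, which gives (S) here because the bromovinyl group outranks the allyl CH2 (the same sense that turns benzaldehyde into (S)-1-phenylbut-3-en-1-ol), at an expected 90–95% ee.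

Step 4
Reactants: 7 (S)-2-bromohexa-1,5-dien-3-ol
Product: 8 (S)-2-bromo-6-methylhepta-1,5-dien-3-ol
Conditions: 2-methyl-2-butene (excess), second-generation Grubbs catalyst RuCl2(=CHPh)(PCy3)(H2IMes) (3 mol%), CH2Cl2, 40 °C
Reagents that add atoms: 2-methyl-2-butene, CC=C(C)C
Why: Olefin cross-metathesis: only the monosubstituted alkene enters the cycle (the 2-bromo-1,1-disubstituted alkene is inert) and the excess trisubstituted partner caps it as the prenyl group.

Step 5
Reactants: 8 (S)-2-bromo-6-methylhepta-1,5-dien-3-ol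
Product: 9 (S)-2-bromo-6-methylhepta-1,5-dien-3-yl (Z)-2-methylbut-2-enoate
Conditions: LiN(SiMe3)2, THF, −78 °C; then (Z)-2-methylbut-2-enoic anhydride, −78 → 0 °C
Reagents that add atoms: (Z)-2-methylbut-2-enoic anhydride (angelic anhydride), C/C=C(/C)C(=O)OC(=O)/C(C)=C\C
Why: O-acylation of the lithium alkoxide by the symmetric anhydride with no nucleophilic catalyst, which avoids the addition–elimination path that isomerises angelates to tiglates; the C–O bond at the stereocentre is not broken.

Step 6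
Reactants: 4 3-methyl-2,4-bis(triisopropylsilyloxy)phenol; 9 (S)-2-bromo-6-methylhepta-1,5-dien-3-yl (Z)-2-methylbut-2-enoate
Product: 13 (S)-2-[2-hydroxy-4-methyl-3,5-bis(triisopropylsilyloxy)phenyl]-6-methylhepta-1,5-dien-3-yl (Z)-2-methylbut-2-enoate, via hydrosilyl ether 10 (not isolated), via borylated hydrosilyl ether 11 (not isolated), via hydroxyaryl boronate 12 (not isolated)
Conditions: Et2SiH2, [Ir(cod)Cl]2 cat., THF, rt; then B2pin2, HBpin cat., [Ir(cod)Cl]2/dtbpy cat., THF, 80 °C; then 9, Pd(OAc)2/SPhos cat., aq K3PO4, THF, 25–40 °C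
Reagents that add atoms: none
Why: Dehydrogenative O-silylation and Hartwig silyl-directed ortho C–H borylation put boron on the only C–H next to the new oxygen (C6); after in-flask hydrolysis of the Si–O bond, a Suzuki–Miyaura coupling follows in which oxidative addition to the vinyl bromide outpaces ionisation of the allylic ester, so the stereocentre is untouched.

Step 7
Reactants: 13 (S)-2-[2-hydroxy-4-methyl-3,5-bis(triisopropylsilyloxy)phenyl]-6-methylhepta-1,5-dien-3-yl (Z)-2-methylbut-2-enoate
Product: 14 (S)-2-[2-acetoxy-4-methyl-3,5-bis(triisopropylsilyloxy)phenyl]-6-methylhepta-1,5-dien-3-yl (Z)-2-methylbut-2-enoate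
Conditions: Ac2O, Et3N, DMAP cat., CH2Cl2, 0 °C → rt
Reagents that add atoms: acetic anhydride, CC(=O)OC(C)=O
Why: DMAP-catalysed acyl transfer to the only free hydroxyl fixes the acetate on O-2 with no regioisomer possible.

Step 8
Reactants: 14 (S)-2-[2-acetoxy-4-methyl-3,5-bis(triisopropylsilyloxy)phenyl]-6-methylhepta-1,5-dien-3-yl (Z)-2-methylbut-2-enoate
Product: 15 (S)-2-(2-acetoxy-3,5-dihydroxy-4-methylphenyl)-6-methylhepta-1,5-dien-3-yl (Z)-2-methylbut-2-enoate
Conditions: KHF2, MeOH, rt
Reagents that add atoms: none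
Why: Fluoride-driven desilylation of the two aryl silyl ethers in a weakly acidic medium where no phenoxide forms, so the acetate should neither migrate to the neighbouring hydroxyl nor be methanolysed, and the Z-enoate and stereocentre are unaffected.

**Compound list**

1 | 2-methylresorcinol | Cc1c(O)cccc1O | starting material
2 | 2,6-bis(triisopropylsilyloxy)toluene | Cc1c(O[Si](C(C)C)(C(C)C)C(C)C)cccc1O[Si](C(C)C)(C(C)C)C(C)C | intermediate
3 | 2-{[3-methyl-2,4-bis(triisopropylsilyloxy)phenoxy]carbonyl}benzoic acid (aryl hydrogen phthalate) | Cc1c(O[Si](C(C)C)(C(C)C)C(C)C)ccc(OC(=O)c2ccccc2C(=O)O)c1O[Si](C(C)C)(C(C)C)C(C)C | intermediate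
4 | 3-methyl-2,4-bis(triisopropylsilyloxy)phenol | Cc1c(O[Si](C(C)C)(C(C)C)C(C)C)ccc(O)c1O[Si](C(C)C)(C(C)C)C(C)C | intermediate
5 | 2-bromoprop-2-en-1-ol | OCC(Br)=C | starting material
6 | 2-bromoprop-2-enal (2-bromoacrolein) | O=CC(Br)=C | intermediate
7 | (S)-2-bromohexa-1,5-dien-3-ol | C=C(Br)[C@H](CC=C)O | intermediate
8 | (S)-2-bromo-6-methylhepta-1,5-dien-3-ol | C=C(Br)[C@H](CC=C(C)C)O | intermediate
9 | (S)-2-bromo-6-methylhepta-1,5-dien-3-yl (Z)-2-methylbut-2-enoate | C=C(Br)[C@H](CC=C(C)C)OC(=O)/C(C)=C\C | intermediate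
10 | diethyl[3-methyl-2,4-bis(triisopropylsilyloxy)phenoxy]silane (hydrosilyl ether) | Cc1c(O[Si](C(C)C)(C(C)C)C(C)C)ccc(O[SiH](CC)CC)c1O[Si](C(C)C)(C(C)C)C(C)C | intermediate
11 | diethyl[3-methyl-6-(4,4,5,5-tetramethyl-1,3,2-dioxaborolan-2-yl)-2,4-bis(triisopropylsilyloxy)phenoxy]silane | Cc1c(O[Si](C(C)C)(C(C)C)C(C)C)cc(B2OC(C)(C)C(C)(C)O2)c(O[SiH](CC)CC)c1O[Si](C(C)C)(C(C)C)C(C)C | intermediate
12 | 3-methyl-6-(4,4,5,5-tetramethyl-1,3,2-dioxaborolan-2-yl)-2,4-bis(triisopropylsilyloxy)phenol | Cc1c(O[Si](C(C)C)(C(C)C)C(C)C)cc(B2OC(C)(C)C(C)(C)O2)c(O)c1O[Si](C(C)C)(C(C)C)C(C)C | intermediate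
13 | (S)-2-[2-hydroxy-4-methyl-3,5-bis(triisopropylsilyloxy)phenyl]-6-methylhepta-1,5-dien-3-yl (Z)-2-methylbut-2-enoate | C=C(c1cc(O[Si](C(C)C)(C(C)C)C(C)C)c(C)c(O[Si](C(C)C)(C(C)C)C(C)C)c1O)[C@H](CC=C(C)C)OC(=O)/C(C)=C\C | intermediate
14 | (S)-2-[2-acetoxy-4-methyl-3,5-bis(triisopropylsilyloxy)phenyl]-6-methylhepta-1,5-dien-3-yl (Z)-2-methylbut-2-enoate | C=C(c1cc(O[Si](C(C)C)(C(C)C)C(C)C)c(C)c(O[Si](C(C)C)(C(C)C)C(C)C)c1OC(C)=O)[C@H](CC=C(C)C)OC(=O)/C(C)=C\C | intermediate
15 | (S)-2-(2-acetoxy-3,5-dihydroxy-4-methylphenyl)-6-methylhepta-1,5-dien-3-yl (Z)-2-methylbut-2-enoate (CNP0147405.1) | C=C(c1cc(O)c(C)c(O)c1OC(C)=O)[C@H](CC=C(C)C)OC(=O)/C(C)=C\C | target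

**Step count and risks**

Total steps: 8. Longest linear sequence: 6 (steps 3, 4, 5, 6, 7, 8; the arene branch joins after 2 steps).

The three steps most likely to fail are steps 6, 2 and 3.

Step 6 is the most exposed: it strings two iridium-catalysed stages and a palladium coupling together, with a free phenoxide sitting next to an allylic ester and a silyl ether. The fallback reverses the order of metalation and sets out from 4, returning at 13. Compound 4 is iodinated ortho to the free hydroxyl (N-iodosuccinimide, TsOH cat., CH2Cl2, 0 °C) to give 6-iodo-3-methyl-2,4-bis(triisopropylsilyloxy)phenol F1. Deprotonation with MeMgCl and iodine–magnesium exchange with iPrMgCl·LiCl at −20 °C give the aryl Grignard magnesium phenoxide F2. ZnCl2 converts it into the arylzinc chloride F3, and Negishi coupling with 9 (Pd(OAc)2/SPhos cat., THF, rt) gives 13 under base-free conditions.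

Step 2 may give bis-hydroxylation or react sluggishly next to the bulky silyloxy group. The fallback builds the C–O bond from a C–C bond instead; it sets out from 1 and returns at 4. Vilsmeier–Haack formylation of 1 (POCl3, DMF; then H2O) gives 2,4-dihydroxy-3-methylbenzaldehyde F4. Silylation (iPr3SiOTf, 2,6-lutidine, CH2Cl2) gives 3-methyl-2,4-bis(triisopropylsilyloxy)benzaldehyde F5. Baeyer–Villiger oxidation with mCPBA (CH2Cl2, 0 °C) gives 3-methyl-2,4-bis(triisopropylsilyloxy)phenyl formate F6, which NaHCO3 in MeOH cleaves to 4.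

Step 3 depends on a volatile, polymerisable aldehyde and on reagent control for the only stereocentre. The fallback makes the C–C bond first and sets the centre by reduction; it sets out from 6 and returns at 7. Allylmagnesium bromide (Et2O, −78 °C) adds to 6 to give racemic 2-bromohexa-1,5-dien-3-ol F7. Dess–Martin oxidation (NaHCO3-buffered, CH2Cl2, 0 °C) gives 2-bromohexa-1,5-dien-3-one F8. Corey–Bakshi–Shibata reduction with (R)-2-methyl-CBS-oxazaborolidine and catecholborane (toluene, −78 °C), in which the bromovinyl group acts as the large substituent, gives 7.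

**Further compounds**

F1 | step 6 | 6-iodo-3-methyl-2,4-bis(triisopropylsilyloxy)phenol | Cc1c(O[Si](C(C)C)(C(C)C)C(C)C)cc(I)c(O)c1O[Si](C(C)C)(C(C)C)C(C)C
F2 | step 6 | aryl Grignard magnesium phenoxide | Cc1c(O[Si](C(C)C)(C(C)C)C(C)C)cc([Mg]Cl)c(O[Mg]Cl)c1O[Si](C(C)C)(C(C)C)C(C)C
F3 | step 6 | arylzinc chloride | Cc1c(O[Si](C(C)C)(C(C)C)C(C)C)cc([Zn]Cl)c(O[Mg]Cl)c1O[Si](C(C)C)(C(C)C)C(C)C
F4 | step 2 | 2,4-dihydroxy-3-methylbenzaldehyde | Cc1c(O)ccc(C=O)c1O
F5 | step 2 | 3-methyl-2,4-bis(triisopropylsilyloxy)benzaldehyde | Cc1c(O[Si](C(C)C)(C(C)C)C(C)C)ccc(C=O)c1O[Si](C(C)C)(C(C)C)C(C)C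
F6 | step 2 | 3-methyl-2,4-bis(triisopropylsilyloxy)phenyl formate | Cc1c(O[Si](C(C)C)(C(C)C)C(C)C)ccc(OC=O)c1O[Si](C(C)C)(C(C)C)C(C)C
F7 | step 3 | racemic 2-bromohexa-1,5-dien-3-ol | C=C(Br)C(O)CC=C
F8 | step 3 | 2-bromohexa-1,5-dien-3-one | C=C(Br)C(=O)CC=C
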